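## Retrosynthetic overview

1. Hippolide E (20) ⇐ 24‑aldehyde 19 by 1,2‑reduction of the E‑enal (last step).
2. 19 ⇐ C4–C5 disconnection: enantioselective vinylogous Mukaiyama aldol of silyl dienol ether 16 onto the Z‑formyl acrylate 5; the new C4–O closes onto C1 (sets C4‑R, the 6E alkene and the butenolide together).
3. 5 ⇐ γ‑hydroxybutenolide 4 ⇐ 3‑(silyloxymethyl)furan 2 by singlet‑oxygen oxidation (from furan‑3‑ylmethanol 1).
4. 16 ⇐ E‑2‑alkylbut‑2‑enal 15 ⇐ aldehyde 10 + acetaldehyde 11; 10 ⇐ farnesyl bromide 6 + C3 acetal bromide 7.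
5. Ring order: one ring only – formed as the γ‑hydroxybutenolide (step 2), opened (step 3), re‑closed on the C4 oxygen as the final butenolide (step 7).

Assumption (biosynthesis): a β‑substituted furan is oxidised to a γ‑hydroxybutenolide (masked Z‑formylacrylic acid), the C1 carboxyl closes onto the C4 hydroxyl (neomanoalide‑type lactone), and the E‑24‑enal is reduced last.

Assumption (sense of induction): the L‑tryptophan oxazaborolidinone directs Re‑face attack on the formyl group (Corey model), giving 4R; if the opposite sense is found, the D‑tryptophan reagent is used with no other change.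

## Route

Step 1
Reactants: 1 furan-3-ylmethanol
Product: 2 triethyl(furan-3-ylmethoxy)silane
Conditions: TESCl, imidazole, CH2Cl2, 0 °C → rt
Reagents that add atoms: chlorotriethylsilane CC[Si](Cl)(CC)CC
Why: Imidazole‑promoted silylation of a primary alcohol; TES masks the OH from the boron Lewis acid of step 7 and is labile enough to be removed in that step's acidic work‑up.

Step 2
Reactants: 2 triethyl(furan-3-ylmethoxy)silane
Product: 4 5-hydroxy-4-{[(triethylsilyl)oxy]methyl}furan-2(5H)-one, via furan endoperoxide 3 (not isolated)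
Conditions: O2, hν (visible), TPP (0.5 mol%), i-Pr2NEt (3 equiv), CH2Cl2, −78 °C, then rt; aq. citric acid work-up
Reagents that add atoms: dioxygen O=O
Why: [4+2] cycloaddition of singlet oxygen to the furan, then Kornblum–DeLaMare fragmentation in which the hindered base removes the less hindered C5–H, so the carbonyl ends up remote from the CH2OSi group (Faulkner conditions for 3‑alkylfurans); this is the biomimetic furan → γ‑hydroxybutenolide oxidation.

Step 3
Reactants: 4 5-hydroxy-4-{[(triethylsilyl)oxy]methyl}furan-2(5H)-one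
Product: 5 methyl (2Z)-3-formyl-4-[(triethylsilyl)oxy]but-2-enoate
Conditions: MeI, K2CO3, DMF, 0 °C, 1 h; used without delay
Reagents that add atoms: iodomethane CI
Why: The pseudo‑acid ionises as its ring‑opened carboxylate, and SN2 O‑alkylation of that carboxylate gives the open‑chain ester with the formyl group held cis to the ester, as known for cis‑β‑formylcrotonic acid.

Step 4
Reactants: 6 (2E,6E)-farnesyl bromide; 7 2-(2-bromoethyl)-1,3-dioxolane
Product: 10 (5E,9E)-6,10,14-trimethylpentadeca-5,9,13-trienal, via acetal Grignard reagent 8 (not isolated), via dioxolane acetal 9 (not isolated)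
Conditions: Mg, THF, ≤30 °C (from 7); then 6, Li2CuCl4 (3 mol%), THF, −20 → 0 °C; then 2 M HCl, THF, rt
Reagents that add atoms: water O
Why: Grignard formation, then copper‑catalysed (Kochi) sp3–allyl cross‑coupling by SN2 at the primary allylic bromide with retention of the 2E,6E geometry, then acid hydrolysis of the dioxolane.

Step 5
Reactants: 10 (5E,9E)-6,10,14-trimethylpentadeca-5,9,13-trienal; 11 acetaldehyde
Product: 15 (2E,5E,9E)-2-ethylidene-6,10,14-trimethylpentadeca-5,9,13-trienal, via cyclohexylimine 12 (not isolated), via aldol imine adduct 13 (not isolated), via hydroxy aldehyde 14 (not isolated)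
Conditions: c-HexNH2, 4 Å MS, Et2O, rt; LDA, THF, −78 → 0 °C, then 11, −78 °C; then aq. oxalic acid, THF, rt → 50 °C
Reagents that add atoms: water O
Why: Wittig directed aldol condensation – the lithiated imine adds to acetaldehyde without self‑condensation, and acid hydrolysis with dehydration gives the thermodynamically favoured E‑enal (CHO trans to CH3).

Step 6
Reactants: 15 (2E,5E,9E)-2-ethylidene-6,10,14-trimethylpentadeca-5,9,13-trienal
Product: 16 tert-butyl{[(1E,5E,9E)-2-ethenyl-6,10,14-trimethylpentadeca-1,5,9,13-tetraen-1-yl]oxy}dimethylsilane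
Conditions: TBSOTf, Et3N, CH2Cl2, 0 °C → rt
Reagents that add atoms: tert-butyldimethylsilyl trifluoromethanesulfonate CC(C)(C)[Si](C)(C)OS(=O)(=O)C(F)(F)F
Why: Soft enolisation (O‑silylation, then deprotonation at C5, the only γ‑position) gives the silyl dienol ether, as for tiglic aldehyde; the 1E/1Z ratio does not matter for step 7.

Step 7
Reactants: 5 methyl (2Z)-3-formyl-4-[(triethylsilyl)oxy]but-2-enoate; 16 tert-butyl{[(1E,5E,9E)-2-ethenyl-6,10,14-trimethylpentadeca-1,5,9,13-tetraen-1-yl]oxy}dimethylsilane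
Product: 19 (2E,5E,9E)-2-{2-[(2R)-3-(hydroxymethyl)-5-oxo-2,5-dihydrofuran-2-yl]ethylidene}-6,10,14-trimethylpentadeca-5,9,13-trienal, via hydroxy ester 17 (not isolated), via silyl ether butenolide 18 (not isolated)
Conditions: B-phenyl oxazaborolidinone from N-Ts-L-tryptophan (1.0 equiv), i-PrOH (1.2 equiv), EtCN, −78 °C; then 1 M HCl, THF, 0 °C → rt
Reagents that add atoms: none
Why: Oxazaborolidinone‑promoted vinylogous Mukaiyama aldol (Kalesse type) – γ‑attack of the dienol ether on the Re face of the boron‑bound formyl group sets C4 as R and gives the E‑enal (formyl trans to C5); the C4–OH is cis to the ester and lactonises (the biomimetic C1→C4–O ring closure), and the same acid removes TES.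

Step 8
Reactants: 19 (2E,5E,9E)-2-{2-[(2R)-3-(hydroxymethyl)-5-oxo-2,5-dihydrofuran-2-yl]ethylidene}-6,10,14-trimethylpentadeca-5,9,13-trienal
Product: 20 Hippolide E
Conditions: NaBH4, CeCl3·7H2O, MeOH, −40 °C
Reagents that add atoms: none
Why: Luche reduction – 1,2‑selective reduction of the enal leaves the β,β‑disubstituted butenolide and the C4 stereocentre untouched; it mirrors the last biosynthetic reduction.

## Compound list

1 | furan-3-ylmethanol | OCc1ccoc1 | starting material
2 | triethyl(furan-3-ylmethoxy)silane | CC[Si](CC)(CC)OCc1ccoc1 | intermediate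
3 | 5-{[(triethylsilyl)oxy]methyl}-2,3,7-trioxabicyclo[2.2.1]hept-5-ene (racemic) | CC[Si](CC)(CC)OCC1=CC2OOC1O2 | intermediate
4 | 5-hydroxy-4-{[(triethylsilyl)oxy]methyl}furan-2(5H)-one (racemic hemiacetal) | CC[Si](CC)(CC)OCC1=CC(=O)OC1O | intermediate
5 | methyl (2Z)-3-formyl-4-[(triethylsilyl)oxy]but-2-enoate | COC(=O)/C=C(\C=O)CO[Si](CC)(CC)CC | intermediate
6 | (2E,6E)-farnesyl bromide, (2E,6E)-1-bromo-3,7,11-trimethyldodeca-2,6,10-triene | CC(C)=CCC/C(C)=C/CC/C(C)=C/CBr | starting material
7 | 2-(2-bromoethyl)-1,3-dioxolane | BrCCC1OCCO1 | starting material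
8 | [2-(1,3-dioxolan-2-yl)ethyl]magnesium bromide | Br[Mg]CCC1OCCO1 | intermediate
9 | 2-[(4E,8E)-5,9,13-trimethyltetradeca-4,8,12-trien-1-yl]-1,3-dioxolane | CC(C)=CCC/C(C)=C/CC/C(C)=C/CCCC1OCCO1 | intermediate
10 | (5E,9E)-6,10,14-trimethylpentadeca-5,9,13-trienal | CC(C)=CCC/C(C)=C/CC/C(C)=C/CCCC=O | intermediate
11 | acetaldehyde | CC=O | starting material
12 | (5E,9E)-N-cyclohexyl-6,10,14-trimethylpentadeca-5,9,13-trien-1-imine | CC(C)=CCC/C(C)=C/CC/C(C)=C/CCCC=NC1CCCCC1 | intermediate
13 | (6E,10E)-3-[(cyclohexylimino)methyl]-7,11,15-trimethylhexadeca-6,10,14-trien-2-ol (diastereomer mixture) | CC(C)=CCC/C(C)=C/CC/C(C)=C/CCC(C=NC1CCCCC1)C(C)O | intermediate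
14 | (5E,9E)-2-(1-hydroxyethyl)-6,10,14-trimethylpentadeca-5,9,13-trienal (diastereomer mixture) | CC(C)=CCC/C(C)=C/CC/C(C)=C/CCC(C=O)C(C)O | intermediate
15 | (2E,5E,9E)-2-ethylidene-6,10,14-trimethylpentadeca-5,9,13-trienal | CC(C)=CCC/C(C)=C/CC/C(C)=C/CC/C(C=O)=C\C | intermediate
16 | tert-butyl{[(1E,5E,9E)-2-ethenyl-6,10,14-trimethylpentadeca-1,5,9,13-tetraen-1-yl]oxy}dimethylsilane | CC(C)=CCC/C(C)=C/CC/C(C)=C/CC/C(C=C)=C\O[Si](C)(C)C(C)(C)C | intermediate
17 | methyl (2Z,4R,6E,10E,14E)-7-formyl-4-hydroxy-11,15,19-trimethyl-3-{[(triethylsilyl)oxy]methyl}icosa-2,6,10,14,18-pentaenoate | CC(C)=CCC/C(C)=C/CC/C(C)=C/CC/C(=C\C[C@@H](O)/C(CO[Si](CC)(CC)CC)=C\C(=O)OC)C=O | intermediate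
18 | (2E,5E,9E)-6,10,14-trimethyl-2-{2-[(2R)-5-oxo-3-{[(triethylsilyl)oxy]methyl}-2,5-dihydrofuran-2-yl]ethylidene}pentadeca-5,9,13-trienal | CC(C)=CCC/C(C)=C/CC/C(C)=C/CC/C(=C\C[C@H]1OC(=O)C=C1CO[Si](CC)(CC)CC)C=O | intermediate
19 | (2E,5E,9E)-2-{2-[(2R)-3-(hydroxymethyl)-5-oxo-2,5-dihydrofuran-2-yl]ethylidene}-6,10,14-trimethylpentadeca-5,9,13-trienal | CC(C)=CCC/C(C)=C/CC/C(C)=C/CC/C(=C\C[C@H]1OC(=O)C=C1CO)C=O | intermediate
20 | Hippolide E, (5R)-4-(hydroxymethyl)-5-[(2E,6E,10E)-3-(hydroxymethyl)-7,11,15-trimethylhexadeca-2,6,10,14-tetraen-1-yl]furan-2(5H)-one | CC(C)=CCC/C(C)=C/CC/C(C)=C/CC/C(=C\C[C@H]1OC(=O)C=C1CO)CO | target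

## Step count and weak points

Total steps: 8. Longest linear sequence: 5 (steps 4–8, from farnesyl bromide 6).

Step 7 is the most likely to fail. The cis ester of 5 may take part (cyclic acyl‑oxocarbenium) and erode the enantioselectivity, this class of aldehyde is untested with the oxazaborolidinone, and 5 can isomerise. The fallback sets out from 5 and 10. Brown allylboration of 5 with (+)-B-allyldiisopinocampheylborane (Et2O, −78 °C; the antipode that gives (R)-1-phenylbut-3-en-1-ol from benzaldehyde), then ethanolamine work‑up and acid‑catalysed lactonisation, gives (5R)-5-(prop-2-en-1-yl)-4-{[(triethylsilyl)oxy]methyl}furan-2(5H)-one F1. α‑Methylenation of 10 (aqueous formaldehyde, pyrrolidine/propionic acid, i-PrOH, 45 °C) gives (5E,9E)-6,10,14-trimethyl-2-methylidenepentadeca-5,9,13-trienal F2. E‑selective cross‑metathesis of F1 with F2 (Hoveyda–Grubbs II, CH2Cl2, 40 °C) comes back to the route at 18, which is desilylated to 19 as in step 7. The stereocentre then comes from a reagent‑controlled allylboration and the trisubstituted alkene from metathesis, and steps 5 and 6 are not needed; the main risk is competing metathesis at the prenyl‑type alkenes.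

Step 3 is the second risk. The open Z‑formyl ester may isomerise to the E isomer or be too labile to handle. The fallback sets out from 4. Methylation as in step 3 followed by deliberate equilibration with catalytic iodine (CH2Cl2, daylight) gives the stable isomer methyl (2E)-3-formyl-4-[(triethylsilyl)oxy]but-2-enoate F3. The same oxazaborolidinone aldol with 16 gives methyl (2E,4R,6E,10E,14E)-7-formyl-4-hydroxy-11,15,19-trimethyl-3-{[(triethylsilyl)oxy]methyl}icosa-2,6,10,14,18-pentaenoate F4, which cannot lactonise. Sensitised photochemical E→Z isomerisation of the enoate then triggers lactonisation and comes back to the route at 18. The ring is closed by an isomerisation–lactonisation instead of directly from a Z aldehyde; the enal may need re‑equilibration to E afterwards.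

Step 4 is the third risk. The copper‑catalysed coupling can give SN2′ (linalyl‑type) product and Wurtz dimer, and Grignard reagent 8 is thermally fragile. The fallback sets out from 6. The lithio derivative of purchased 2-[2-(phenylsulfonyl)ethyl]-1,3-dioxolane (O=S(=O)(CCC1OCCO1)c1ccccc1; n-BuLi, THF/DMPU, −78 °C) is alkylated with 6 to give 2-[(4E,8E)-5,9,13-trimethyl-2-(phenylsulfonyl)tetradeca-4,8,12-trien-1-yl]-1,3-dioxolane F5 by clean SN2 at the allylic bromide. Reductive removal of the sulfone (Na/Hg, Na2HPO4, MeOH, −20 °C) comes back to the route at 9, which is hydrolysed to 10 as in step 4.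

## Further compounds

F1 | step 7 | (5R)-5-(prop-2-en-1-yl)-4-{[(triethylsilyl)oxy]methyl}furan-2(5H)-one | C=CC[C@H]1OC(=O)C=C1CO[Si](CC)(CC)CC
F2 | step 7 | (5E,9E)-6,10,14-trimethyl-2-methylidenepentadeca-5,9,13-trienal | CC(C)=CCC/C(C)=C/CC/C(C)=C/CCC(=C)C=O
F3 | step 3 | methyl (2E)-3-formyl-4-[(triethylsilyl)oxy]but-2-enoate | COC(=O)/C=C(/C=O)CO[Si](CC)(CC)CC
F4 | step 3 | methyl (2E,4R,6E,10E,14E)-7-formyl-4-hydroxy-11,15,19-trimethyl-3-{[(triethylsilyl)oxy]methyl}icosa-2,6,10,14,18-pentaenoate | CC(C)=CCC/C(C)=C/CC/C(C)=C/CC/C(=C\C[C@@H](O)/C(CO[Si](CC)(CC)CC)=C/C(=O)OC)C=O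
F5 | step 4 | 2-[(4E,8E)-5,9,13-trimethyl-2-(phenylsulfonyl)tetradeca-4,8,12-trien-1-yl]-1,3-dioxolane | CC(C)=CCC/C(C)=C/CC/C(C)=C/CC(CC1OCCO1)S(=O)(=O)c1ccccc1
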